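**Retrosynthetic overview**
1. Late stage: the O2' hydrogen sulfate, the exocyclic C4=C11 alkene and the C13 and C14 methyl groups are all derived from a trans-decalin that carries a ketal at C4, a ketone at C8 and an axial ester on C9.
2. Key disconnection C7–C8 of ring B (C5–C10): C9 bears two one-carbon arms, C14 and ring carbon C8, and both are ester groups of one malonate in the open precursor, so C9 is not a stereocentre until ring B is closed by a Dieckmann condensation under equilibrating conditions.
3. The open triester is cut at C9–C15 (malonate benzylation), C5–C6 (Michael addition of a chiral imine to tert-butyl acrylate) and C9–C10 (amine-catalysed asymmetric Michael addition of dimethyl malonate to 2-methylcyclohex-2-en-1-one).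
4. The benzylic bromide comes from 3-bromo-4,5-dihydroxybenzaldehyde, with O2' as MOM ether, O3' as benzyl ether and the C5' carbinol as TBDPS ether.
5. Ring order: ring A (C1–C5, C10) is bought; ring B is formed in the key step.

Key step: step 12

Conventions: C4 carries the exocyclic methylene C11; C3, C2 and C1 lead to the ring-fusion carbon C10; C9 carries methyl C14 and benzylic C15; C8 carries methyl C13; C7 and C6 lead to C5 with methyl C12; the arene is C1'–C6' with C1' on C15; β is the face of C12. ArA = 3-(benzyloxy)-5-[(tert-butyldiphenylsilyloxy)methyl]-2-(methoxymethoxy)phenyl; ArB = its 3-hydroxy analogue; ArC = its 3-(triisopropylsilyloxy) analogue; ArD = 2-hydroxy-3-(triisopropylsilyloxy)-5-[(tert-butyldiphenylsilyloxy)methyl]phenyl.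

The cinchona primary amine in step 1 is the one that gives the C10 configuration drawn for 3.

**Route**

Step 1
Reactants: 1 2-methylcyclohex-2-en-1-one; 2 dimethyl malonate
Product: 3 dimethyl 2-[(1R,2S)-2-methyl-3-oxocyclohexyl]propanedioate (C10 set; the C5 methyl centre is epimerisable and is shown trans)
Conditions: 9-amino-9-deoxy-epi-quinine or 9-amino-9-deoxy-epi-quinidine (20 mol%, pseudo-enantiomer giving 3), PhCO2H (40 mol%), THF, 40 °C
Reagents that add atoms: none
Why: Iminium activation of the α-branched enone by the cinchona primary amine, with its quinuclidine deprotonating the malonate (asymmetric Michael addition), should deliver C9 to one face of C10 and so set C10 with its hydrogen α, while C5 forms as an epimer mixture that is erased in step 2.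

Step 2
Reactants: 3 dimethyl 2-[(1R,2S)-2-methyl-3-oxocyclohexyl]propanedioate; 4 tert-butyl acrylate
Product: 7 dimethyl 2-[(1S,2S)-2-(3-tert-butoxy-3-oxopropyl)-2-methyl-3-oxocyclohexyl]propanedioate, via imine 5 (not isolated), via adduct imine 6 (not isolated)
Conditions: (S)-1-phenylethylamine, 4 Å MS, toluene, 40 °C; then 4, THF, 60 °C; then 20% aq AcOH, rt
Reagents that add atoms: water, O
Why: The imine reacts through its more substituted secondary enamine tautomer in an aza-ene-type Michael addition with internal N–H transfer (Michael reaction of a chiral imine), so only C5 is alkylated, and the acrylate should enter anti to the C10 malonate arm, which 1,2-allylic strain holds pseudo-axial and which is the sense the (S)-auxiliary is also expected to favour, giving the quaternary C5 centre with the propanoate arm trans to the malonate arm before mild hydrolysis returns the ketone.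

Step 3
Reactants: 7 dimethyl 2-[(1S,2S)-2-(3-tert-butoxy-3-oxopropyl)-2-methyl-3-oxocyclohexyl]propanedioate
Product: 8 dimethyl 2-[(6S,7S)-6-(3-tert-butoxy-3-oxopropyl)-6-methyl-1,4-dioxaspiro[4.5]decan-7-yl]propanedioate
Conditions: TMSOCH2CH2OTMS, TMSOTf (5 mol%), CH2Cl2, −78 → −20 °C; pyridine quench
Reagents that add atoms: 1,2-bis(trimethylsilyloxy)ethane, C[Si](C)(C)OCCO[Si](C)(C)C
Why: Silyl-triflate-catalysed acetalisation with the bis-silylated diol works on hindered ketones at low temperature under aprotic conditions that should leave the tert-butyl and methyl esters untouched, and no stereocentre is affected.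

Step 4
Reactants: 9 3-bromo-4,5-dihydroxybenzaldehyde
Product: 10 3-bromo-5-hydroxy-4-(methoxymethoxy)benzaldehyde
Conditions: MOMCl (1.05 equiv), K2CO3 (1.1 equiv), acetone, 0 °C → rt
Reagents that add atoms: chloromethyl methyl ether, COCCl
Why: Williamson-type O-alkylation under one equivalent of weak base should take place at the more acidic hydroxyl para to the aldehyde, which becomes O2'.

Step 5
Reactants: 10 3-bromo-5-hydroxy-4-(methoxymethoxy)benzaldehyde
Product: 11 3-(benzyloxy)-5-bromo-4-(methoxymethoxy)benzaldehyde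
Conditions: BnBr, K2CO3, DMF, rt
Reagents that add atoms: benzyl bromide, BrCc1ccccc1
Why: Williamson ether synthesis on the remaining phenol (O3') installs a base-stable group that can later be removed by hydrogenolysis without touching the MOM ether.

Step 6
Reactants: 11 3-(benzyloxy)-5-bromo-4-(methoxymethoxy)benzaldehyde
Product: 12 [3-(benzyloxy)-5-bromo-4-(methoxymethoxy)phenyl]methanol
Conditions: NaBH4, MeOH/THF, 0 °C
Reagents that add atoms: none
Why: Borohydride reduction of the aryl aldehyde gives the C5' hydroxymethyl group without touching the aryl bromide or the ethers.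

Step 7
Reactants: 12 [3-(benzyloxy)-5-bromo-4-(methoxymethoxy)phenyl]methanol
Product: 13 {[3-(benzyloxy)-5-bromo-4-(methoxymethoxy)phenyl]methoxy}(tert-butyl)diphenylsilane
Conditions: TBDPSCl, imidazole, DMF, rt
Reagents that add atoms: tert-butylchlorodiphenylsilane, CC(C)(C)[Si](Cl)(c1ccccc1)c1ccccc1
Why: Silylation of the primary alcohol gives an ether that is expected to survive alkoxide, ylide, hydride and buffered acid and to fall only to fluoride in the last step.

Step 8
Reactants: 13 {[3-(benzyloxy)-5-bromo-4-(methoxymethoxy)phenyl]methoxy}(tert-butyl)diphenylsilane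
Product: 15 3-(benzyloxy)-5-({[tert-butyl(diphenyl)silyl]oxy}methyl)-2-(methoxymethoxy)benzaldehyde, via aryllithium 14 (not isolated)
Conditions: n-BuLi, THF, −78 °C; then DMF, −78 → 0 °C; H2O
Reagents that add atoms: N,N-dimethylformamide, CN(C)C=O
Why: Bromine–lithium exchange at C1' outruns any deprotonation at −78 °C and the aryllithium, held by the ortho MOM oxygen, is formylated by DMF (Bouveault formylation).

Step 9
Reactants: 15 3-(benzyloxy)-5-({[tert-butyl(diphenyl)silyl]oxy}methyl)-2-(methoxymethoxy)benzaldehyde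
Product: 16 [3-(benzyloxy)-5-({[tert-butyl(diphenyl)silyl]oxy}methyl)-2-(methoxymethoxy)phenyl]methanol
Conditions: NaBH4, MeOH/THF, 0 °C
Reagents that add atoms: none
Why: Borohydride reduction of the aldehyde gives the benzylic alcohol whose carbon becomes C15.

Step 10
Reactants: 16 [3-(benzyloxy)-5-({[tert-butyl(diphenyl)silyl]oxy}methyl)-2-(methoxymethoxy)phenyl]methanol
Product: 17 {[3-(benzyloxy)-5-(bromomethyl)-4-(methoxymethoxy)phenyl]methoxy}(tert-butyl)diphenylsilane
Conditions: CBr4, PPh3, CH2Cl2, 0 °C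
Reagents that add atoms: tetrabromomethane, BrC(Br)(Br)Br
Why: The Appel reaction converts the benzylic alcohol into the bromide under neutral conditions that spare the MOM and silyl ethers.

Step 11
Reactants: 8 dimethyl 2-[(6S,7S)-6-(3-tert-butoxy-3-oxopropyl)-6-methyl-1,4-dioxaspiro[4.5]decan-7-yl]propanedioate; 17 {[3-(benzyloxy)-5-(bromomethyl)-4-(methoxymethoxy)phenyl]methoxy}(tert-butyl)diphenylsilane
Product: 18 dimethyl 2-(ArA-methyl)-2-[(6S,7R)-6-(3-tert-butoxy-3-oxopropyl)-6-methyl-1,4-dioxaspiro[4.5]decan-7-yl]propanedioate (ring-A ketal with trans C5 propanoate and C10 benzylmalonate arms)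
Conditions: NaH, DMF, 0 °C; then 17, n-Bu4NI (10 mol%), 0 → 50 °C
Reagents that add atoms: none
Why: Malonic ester alkylation (SN2) should work because the C9–H is the only site acidic enough for NaH and the benzylic bromide is a reactive electrophile, and since the two ester groups on C9 are identical no stereocentre is created here.

Step 12
Reactants: 18 dimethyl 2-(ArA-methyl)-2-[(6S,7R)-6-(3-tert-butoxy-3-oxopropyl)-6-methyl-1,4-dioxaspiro[4.5]decan-7-yl]propanedioate
Product: 19 trans-decalin enol keto diester (C4 ethylene ketal; 5β-CH3; 10α-H; C7 CO2t-Bu; C8 enol OH; 9β-CO2CH3 axial; 9α-CH2ArA)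
Conditions: KOt-Bu (1.2 equiv), THF (0.02 M), 0 °C → rt; then MeOH (5 equiv), 60 °C; AcOH quench
Reagents that add atoms: none
Why: KOt-Bu deprotonates C7, the only enolisable carbon because C9 is quaternary, and the tert-butyl ester enolate adds to one of the two diastereotopic methyl ester carbonyls on C9; loss of methoxide forms the C7–C8 bond and the product is held as its stabilised enolate, which drives the closure. The closest known reaction is the Dieckmann condensation of a 1,7-diester, including its reversal by retro-Claisen attack of methoxide on C8, which the added methanol is meant to enable so that the two ring-closed diastereomers can interconvert. Ring B closes in the 6-exo-trig mode, the enolate carbon C7 attacking the ester carbonyl that becomes C8. The new stereocentre C9 is controlled by the chair of the forming trans-decalin, in which the β-axial site on C9 is syn-axial to the C5 methyl C12: the flat ester should tolerate that contact better than the CH2ArA group, so the ester is expected to end axial (the future C14) and the benzyl group equatorial. The step needs selection between two ester groups that differ only in this steric environment, so a moderate preference is expected and the minor C9 epimer would be removed by chromatography; the tert-butyl ester is placed on C7 because it resists exchange with methoxide and can later be removed without touching the C9 ester.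

Step 13
Reactants: 19 trans-decalin enol keto diester
Product: 22 trans-decalin-8-one (C4 ethylene ketal; 5β-CH3; 10α-H; 9β-CO2CH3; 9α-CH2ArA), via acylketene 20 (not isolated), via keto acid 21 (not isolated)
Conditions: DMSO/H2O (20:1), 140 °C
Reagents that add atoms: none
Why: The enolisable tert-butyl β-keto ester should lose tert-butanol thermally to an α-oxo ketene that water traps as the β-keto acid, which decarboxylates (thermal dealkoxycarbonylation), whereas the C9 methyl ester has no α-hydrogen and is too hindered for attack by water.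

Step 14
Reactants: 22 trans-decalin-8-one
Product: 23 8-methylidene trans-decalin (C4 ethylene ketal; 5β-CH3; 10α-H; 9β-CO2CH3; 9α-CH2ArA)
Conditions: Ph3PCH3Br, KOt-Bu, toluene, 90 °C
Reagents that add atoms: methyltriphenylphosphonium bromide, C[P+](c1ccccc1)(c1ccccc1)c1ccccc1.[Br-]
Why: Wittig methylenation with excess non-stabilised ylide at elevated temperature is the usual answer to a ketone flanked by a quaternary carbon, and the hindered C9 ester should not react.

Step 15
Reactants: 23 8-methylidene trans-decalin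
Product: 24 8β-methyl trans-decalin (C4 ethylene ketal; 5β-CH3; 10α-H; 8α-H; 9β-CO2CH3; 9α-CH2ArB)
Conditions: H2 (1 atm), Pd/C, EtOAc, rt
Reagents that add atoms: none
Why: Heterogeneous hydrogenation should deliver hydrogen to C8 from the α face, opposite the axial C9 ester and C5 methyl, which sets C8 with an equatorial β-methyl group, and the same catalyst hydrogenolyses the O3' benzyl ether.

Step 16
Reactants: 24 8β-methyl trans-decalin with free O3' phenol
Product: 25 O3' triisopropylsilyl ether (C4 ethylene ketal; 9β-CO2CH3; 9α-CH2ArC)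
Conditions: TIPSCl, imidazole, DMF, rt
Reagents that add atoms: chlorotriisopropylsilane, CC(C)[Si](Cl)(C(C)C)C(C)C
Why: Silylation of the free phenol gives a bulky ether that should not migrate to the more crowded O2' and that is removed by fluoride together with the TBDPS group.

Step 17
Reactants: 25 O3' triisopropylsilyl ether
Product: 26 9β-hydroxymethyl trans-decalin (C4 ethylene ketal; 8β-CH3; 9α-CH2ArC)
Conditions: i-Bu2AlH, toluene, −78 °C → rt; aq potassium sodium tartrate
Reagents that add atoms: none
Why: Reduction with excess aluminium hydride at room temperature is expected to reach the neopentyl axial ester while leaving the silyl ethers and acetals alone.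

Step 18
Reactants: 26 9β-hydroxymethyl trans-decalin
Product: 27 9β-formyl trans-decalin (C4 ethylene ketal; 8β-CH3; 9α-CH2ArC)
Conditions: Dess–Martin periodinane, CH2Cl2, rt
Reagents that add atoms: none
Why: Dess–Martin oxidation gives the non-enolisable neopentyl aldehyde under near-neutral conditions.

Step 19
Reactants: 27 9β-formyl trans-decalin
Product: 29 9β-methyl trans-decalin (C4 ethylene ketal; 5β-CH3; 8β-CH3; 10α-H; 9α-CH2ArC), via tosylhydrazone 28 (not isolated)
Conditions: TsNHNH2, THF, 50 °C; then catecholborane, CHCl3, 0 °C; then NaOAc·3H2O, 60 °C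
Reagents that add atoms: none
Why: The aldehyde tosylhydrazone is reduced by catecholborane and the borylated sulfonylhydrazine should lose sulfinate and dinitrogen on warming with acetate (reductive deoxygenation through a tosylhydrazone), giving the C14 methyl group under conditions mild enough for the aryl silyl ether.

Step 20
Reactants: 29 9β-methyl trans-decalin
Product: 30 trans-decalin-4-one (5β-CH3; 8β-CH3; 9β-CH3; 10α-H; 9α-CH2ArC)
Conditions: PPTS, acetone/H2O (10:1), 55 °C
Reagents that add atoms: water, O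
Why: Acid-catalysed hydrolysis should be selective because the dialkyl ketal is far more labile than the aryl MOM ether or the silyl ethers under buffered acid in wet acetone.

Step 21
Reactants: 30 trans-decalin-4-one
Product: 31 4-methylidene trans-decalin (5β-CH3; 8β-CH3; 9β-CH3; 10α-H; 9α-CH2ArC)
Conditions: Ph3PCH3Br, KOt-Bu, toluene, 90 °C
Reagents that add atoms: methyltriphenylphosphonium bromide, C[P+](c1ccccc1)(c1ccccc1)c1ccccc1.[Br-]
Why: Wittig methylenation of the C4 ketone next to quaternary C5 forms the exocyclic C4=C11 alkene without protic acid that could move it into the ring.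

Step 22
Reactants: 31 4-methylidene trans-decalin
Product: 33 O2' phenol (4-methylidene trans-decalin with 9α-CH2ArD), via TMS ether 32 (not isolated)
Conditions: TMSOTf, 2,2'-bipyridyl, CH2Cl2, 0 °C; then H2O
Reagents that add atoms: none
Why: The silyl triflate and bipyridyl pair converts an aryl MOM ether into the aryl trimethylsilyl ether, which water cleaves (non-acidic acetal cleavage), so the exocyclic alkene and the TIPS and TBDPS ethers should be left alone.

Step 23
Reactants: 33 O2' phenol
Product: 34 pyridinium salt of the O2' sulfate (O3' TIPS and C5' CH2OTBDPS retained)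
Conditions: SO3·pyridine, pyridine, 50 °C
Reagents that add atoms: sulfur trioxide–pyridine complex, [O-]S(=O)(=O)[n+]1ccccc1
Why: O-sulfation with the SO3–pyridine complex can only take place at O2', the one free hydroxyl, and the small electrophile should reach this flanked phenol on gentle warming.

Step 24
Reactants: 34 pyridinium salt of the O2' sulfate
Product: 35 target, 2-{[(5S,8S,9R,10S)-5,8,9-trimethyl-4-methylidenedecalin-9-yl]methyl}-6-hydroxy-4-(hydroxymethyl)phenyl hydrogen sulfate (locants as defined above)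
Conditions: n-Bu4NF, THF, 0 °C → rt; then Dowex 50W (H+ form), MeOH/H2O, 0 °C
Reagents that add atoms: none
Why: Fluoride cleaves both silyl ethers (desilylation) while aryl sulfate monoesters are inert to fluoride and mild base, and cold cation exchange should release the free hydrogen sulfate.

**Compound list**
1 | 2-methylcyclohex-2-en-1-one | CC1=CCCCC1=O | starting material
2 | dimethyl malonate | COC(=O)CC(=O)OC | starting material
3 | dimethyl 2-[(1R,2S)-2-methyl-3-oxocyclohexyl]propanedioate | O=C1CCC[C@@H](C(C(=O)OC)C(=O)OC)[C@@H]1C | intermediate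
4 | tert-butyl acrylate | C=CC(=O)OC(C)(C)C | starting material
5 | (S)-1-phenylethyl imine of 3 | C[C@H](N=C1CCC[C@@H](C(C(=O)OC)C(=O)OC)[C@@H]1C)c1ccccc1 | intermediate (not isolated)
6 | C5-alkylated imine | C[C@H](N=C1CCC[C@@H](C(C(=O)OC)C(=O)OC)[C@]1(C)CCC(=O)OC(C)(C)C)c1ccccc1 | intermediate (not isolated)
7 | dimethyl 2-[(1S,2S)-2-(3-tert-butoxy-3-oxopropyl)-2-methyl-3-oxocyclohexyl]propanedioate | O=C1CCC[C@@H](C(C(=O)OC)C(=O)OC)[C@]1(C)CCC(=O)OC(C)(C)C | intermediate
8 | dimethyl 2-[(6S,7S)-6-(3-tert-butoxy-3-oxopropyl)-6-methyl-1,4-dioxaspiro[4.5]decan-7-yl]propanedioate | C13(OCCO3)CCC[C@@H](C(C(=O)OC)C(=O)OC)[C@]1(C)CCC(=O)OC(C)(C)C | intermediate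
9 | 3-bromo-4,5-dihydroxybenzaldehyde | O=Cc1cc(O)c(O)c(Br)c1 | starting material
10 | 3-bromo-5-hydroxy-4-(methoxymethoxy)benzaldehyde | O=Cc1cc(O)c(OCOC)c(Br)c1 | intermediate
11 | 3-(benzyloxy)-5-bromo-4-(methoxymethoxy)benzaldehyde | O=Cc1cc(OCc2ccccc2)c(OCOC)c(Br)c1 | intermediate
12 | [3-(benzyloxy)-5-bromo-4-(methoxymethoxy)phenyl]methanol | OCc1cc(OCc2ccccc2)c(OCOC)c(Br)c1 | intermediate
13 | {[3-(benzyloxy)-5-bromo-4-(methoxymethoxy)phenyl]methoxy}(tert-butyl)diphenylsilane | CC(C)(C)[Si](OCc1cc(OCc2ccccc2)c(OCOC)c(Br)c1)(c1ccccc1)c1ccccc1 | intermediate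
14 | aryllithium from 13 (Li at C1') | [Li]c1cc(CO[Si](c2ccccc2)(c2ccccc2)C(C)(C)C)cc(OCc2ccccc2)c1OCOC | intermediate (not isolated)
15 | 3-(benzyloxy)-5-({[tert-butyl(diphenyl)silyl]oxy}methyl)-2-(methoxymethoxy)benzaldehyde | O=Cc1cc(CO[Si](c2ccccc2)(c2ccccc2)C(C)(C)C)cc(OCc2ccccc2)c1OCOC | intermediate
16 | [3-(benzyloxy)-5-({[tert-butyl(diphenyl)silyl]oxy}methyl)-2-(methoxymethoxy)phenyl]methanol | OCc1cc(CO[Si](c2ccccc2)(c2ccccc2)C(C)(C)C)cc(OCc2ccccc2)c1OCOC | intermediate
17 | {[3-(benzyloxy)-5-(bromomethyl)-4-(methoxymethoxy)phenyl]methoxy}(tert-butyl)diphenylsilane | BrCc1cc(CO[Si](c2ccccc2)(c2ccccc2)C(C)(C)C)cc(OCc2ccccc2)c1OCOC | intermediate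
18 | ring-A ketal triester, dimethyl 2-(ArA-methyl)-2-[(6S,7R)-6-(3-tert-butoxy-3-oxopropyl)-6-methyl-1,4-dioxaspiro[4.5]decan-7-yl]propanedioate | C13(OCCO3)CCC[C@@H](C(Cc4cc(CO[Si](c5ccccc5)(c5ccccc5)C(C)(C)C)cc(OCc5ccccc5)c4OCOC)(C(=O)OC)C(=O)OC)[C@]1(C)CCC(=O)OC(C)(C)C | intermediate
19 | trans-decalin enol keto diester (C4 ketal; C7 CO2t-Bu; C8 enol; 9β-CO2CH3; 9α-CH2ArA) | C13(OCCO3)CCC[C@H]2[C@](C(=O)OC)(Cc4cc(CO[Si](c5ccccc5)(c5ccccc5)C(C)(C)C)cc(OCc5ccccc5)c4OCOC)C(O)=C(C(=O)OC(C)(C)C)C[C@]12C | intermediate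
20 | C7 acylketene of the C8 ketone | C13(OCCO3)CCC[C@H]2[C@](C(=O)OC)(Cc4cc(CO[Si](c5ccccc5)(c5ccccc5)C(C)(C)C)cc(OCc5ccccc5)c4OCOC)C(=O)C(=C=O)C[C@]12C | intermediate (not isolated)
21 | C7 carboxylic acid of the C8 ketone | C13(OCCO3)CCC[C@H]2[C@](C(=O)OC)(Cc4cc(CO[Si](c5ccccc5)(c5ccccc5)C(C)(C)C)cc(OCc5ccccc5)c4OCOC)C(=O)C(C(=O)O)C[C@]12C | intermediate (not isolated)
22 | trans-decalin-8-one (C4 ketal; 9β-CO2CH3; 9α-CH2ArA) | C13(OCCO3)CCC[C@H]2[C@](C(=O)OC)(Cc4cc(CO[Si](c5ccccc5)(c5ccccc5)C(C)(C)C)cc(OCc5ccccc5)c4OCOC)C(=O)CC[C@]12C | intermediate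
23 | 8-methylidene trans-decalin (C4 ketal; 9β-CO2CH3; 9α-CH2ArA) | C13(OCCO3)CCC[C@H]2[C@](C(=O)OC)(Cc4cc(CO[Si](c5ccccc5)(c5ccccc5)C(C)(C)C)cc(OCc5ccccc5)c4OCOC)C(=C)CC[C@]12C | intermediate
24 | 8β-methyl trans-decalin (C4 ketal; 9β-CO2CH3; 9α-CH2ArB) | C13(OCCO3)CCC[C@H]2[C@](C(=O)OC)(Cc4cc(CO[Si](c5ccccc5)(c5ccccc5)C(C)(C)C)cc(O)c4OCOC)[C@@H](C)CC[C@]12C | intermediate
25 | O3' triisopropylsilyl ether (C4 ketal; 9β-CO2CH3; 9α-CH2ArC) | C13(OCCO3)CCC[C@H]2[C@](C(=O)OC)(Cc4cc(CO[Si](c5ccccc5)(c5ccccc5)C(C)(C)C)cc(O[Si](C(C)C)(C(C)C)C(C)C)c4OCOC)[C@@H](C)CC[C@]12C | intermediate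
26 | 9β-hydroxymethyl trans-decalin (C4 ketal; 9α-CH2ArC) | C13(OCCO3)CCC[C@H]2[C@](CO)(Cc4cc(CO[Si](c5ccccc5)(c5ccccc5)C(C)(C)C)cc(O[Si](C(C)C)(C(C)C)C(C)C)c4OCOC)[C@@H](C)CC[C@]12C | intermediate
27 | 9β-formyl trans-decalin (C4 ketal; 9α-CH2ArC) | C13(OCCO3)CCC[C@H]2[C@](C=O)(Cc4cc(CO[Si](c5ccccc5)(c5ccccc5)C(C)(C)C)cc(O[Si](C(C)C)(C(C)C)C(C)C)c4OCOC)[C@@H](C)CC[C@]12C | intermediate
28 | tosylhydrazone of 27 | C13(OCCO3)CCC[C@H]2[C@](C=NNS(=O)(=O)c6ccc(C)cc6)(Cc4cc(CO[Si](c5ccccc5)(c5ccccc5)C(C)(C)C)cc(O[Si](C(C)C)(C(C)C)C(C)C)c4OCOC)[C@@H](C)CC[C@]12C | intermediate (not isolated)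
29 | 9β-methyl trans-decalin (C4 ketal; 9α-CH2ArC) | C13(OCCO3)CCC[C@H]2[C@](C)(Cc4cc(CO[Si](c5ccccc5)(c5ccccc5)C(C)(C)C)cc(O[Si](C(C)C)(C(C)C)C(C)C)c4OCOC)[C@@H](C)CC[C@]12C | intermediate
30 | trans-decalin-4-one (9α-CH2ArC) | O=C1CCC[C@H]2[C@](C)(Cc4cc(CO[Si](c5ccccc5)(c5ccccc5)C(C)(C)C)cc(O[Si](C(C)C)(C(C)C)C(C)C)c4OCOC)[C@@H](C)CC[C@]12C | intermediate
31 | 4-methylidene trans-decalin (9α-CH2ArC) | C=C1CCC[C@H]2[C@](C)(Cc4cc(CO[Si](c5ccccc5)(c5ccccc5)C(C)(C)C)cc(O[Si](C(C)C)(C(C)C)C(C)C)c4OCOC)[C@@H](C)CC[C@]12C | intermediate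
32 | O2' trimethylsilyl ether of 33 | C=C1CCC[C@H]2[C@](C)(Cc4cc(CO[Si](c5ccccc5)(c5ccccc5)C(C)(C)C)cc(O[Si](C(C)C)(C(C)C)C(C)C)c4O[Si](C)(C)C)[C@@H](C)CC[C@]12C | intermediate (not isolated)
33 | O2' phenol (9α-CH2ArD) | C=C1CCC[C@H]2[C@](C)(Cc4cc(CO[Si](c5ccccc5)(c5ccccc5)C(C)(C)C)cc(O[Si](C(C)C)(C(C)C)C(C)C)c4O)[C@@H](C)CC[C@]12C | intermediate
34 | pyridinium salt of the O2' sulfate | C=C1CCC[C@H]2[C@](C)(Cc4cc(CO[Si](c5ccccc5)(c5ccccc5)C(C)(C)C)cc(O[Si](C(C)C)(C(C)C)C(C)C)c4OS(=O)(=O)[O-])[C@@H](C)CC[C@]12C.c1cc[nH+]cc1 | intermediate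
35 | CNP0353860.3 | C=C1CCC[C@H]2[C@](C)(Cc3cc(CO)cc(O)c3OS(=O)(=O)O)[C@@H](C)CC[C@]12C | target

**Totals**
Total step count: 24. Longest linear sequence: 21 steps (steps 4–24, from 9); the ring-A branch (steps 1–3) joins at step 11.

**Steps most likely to fail and fallbacks**

Step 12: discrimination between the two ester carbonyls during ring closure may be too small, or equilibration may stay incomplete, so that both C9 epimers form in similar amounts. The fallback sets C9 by alkylation after ring closure and sets out from 8. Dieckmann closure of 8 before benzylation (KOt-Bu, 2.2 equiv, THF/t-BuOH, 60 °C) should give the bicyclic enol keto diester F1, in which C9 still bears hydrogen. Thermolysis in wet DMSO removes the tert-butyl ester and gives the cyclic β-keto methyl ester F2. C-benzylation of its enolate with 17 (K2CO3, acetone, reflux) is expected to occur on the α face, away from the axial C5 methyl that sits 1,3 to C9, as is usual for cyclic β-keto ester enolates next to an angular methyl. This places the ester β-axial and the benzyl group α and returns to the route at 22.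

Step 11: SN2 attack of the crowded tertiary malonate anion of 8 may be slow enough for decomposition of the electron-rich benzylic bromide to take over. The fallback forms C9–C15 before the quaternary C5 centre exists and sets out from 3. Benzylation of the unhindered malonate of 3 with 17 (NaH, DMF) gives the benzylmalonate ketone F3. Its (S)-1-phenylethylamine imine F4 adds tert-butyl acrylate 4 at C5, anti to the now larger C10 arm, to give the adduct imine F5, which aqueous acetic acid hydrolyses to the quaternary ketone F6. Silyl-triflate-catalysed dioxolane formation (TMSOCH2CH2OTMS, TMSOTf cat., CH2Cl2, −78 °C) then rejoins the route at 18.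

Step 15: hydrogen may be delivered to C8 from the wrong face on the metal surface, or hydrogenolysis may extend to the benzylic C–O bond of the silyl ether. The fallback separates the two events and sets out from 23. Radical hydrogen-atom-transfer hydrogenation (Mn(dpm)3, PhSiH3, t-BuOOH, i-PrOH, rt) passes through a tertiary C8 radical that takes up hydrogen axially, which should give the thermodynamically preferred equatorial 8β-methyl compound F7 with the benzyl ether intact. Brief hydrogenolysis (H2, Pd/C, EtOAc) of the O3' benzyl ether then returns to the route at 24.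

**Further compounds**
F1 | step 12 | bicyclic enol keto diester from 8 (C4 ketal; C7 CO2t-Bu; C8 enol; C9 H and CO2CH3) | C13(OCCO3)CCC[C@H]2C(C(=O)OC)C(O)=C(C(=O)OC(C)(C)C)C[C@]12C
F2 | step 12 | cyclic β-keto methyl ester (C4 ketal; C8 ketone; C9 H and CO2CH3) | C13(OCCO3)CCC[C@H]2C(C(=O)OC)C(=O)CC[C@]12C
F3 | step 11 | dimethyl 2-(ArA-methyl)-2-(2-methyl-3-oxocyclohexyl)propanedioate (C10 as in 3; C5 epimerisable) | O=C1CCC[C@@H](C(Cc4cc(CO[Si](c5ccccc5)(c5ccccc5)C(C)(C)C)cc(OCc5ccccc5)c4OCOC)(C(=O)OC)C(=O)OC)[C@@H]1C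
F4 | step 11 | (S)-1-phenylethyl imine of F3 | C[C@H](N=C1CCC[C@@H](C(Cc4cc(CO[Si](c5ccccc5)(c5ccccc5)C(C)(C)C)cc(OCc5ccccc5)c4OCOC)(C(=O)OC)C(=O)OC)[C@@H]1C)c1ccccc1
F5 | step 11 | C5-alkylated imine from F4 | C[C@H](N=C1CCC[C@@H](C(Cc4cc(CO[Si](c5ccccc5)(c5ccccc5)C(C)(C)C)cc(OCc5ccccc5)c4OCOC)(C(=O)OC)C(=O)OC)[C@]1(C)CCC(=O)OC(C)(C)C)c1ccccc1
F6 | step 11 | quaternary C5 ketone with benzylmalonate arm (free C4 ketone analogue of 18) | O=C1CCC[C@@H](C(Cc4cc(CO[Si](c5ccccc5)(c5ccccc5)C(C)(C)C)cc(OCc5ccccc5)c4OCOC)(C(=O)OC)C(=O)OC)[C@]1(C)CCC(=O)OC(C)(C)C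
F7 | step 15 | 8β-methyl trans-decalin with O3' benzyl ether retained (C4 ketal; 9β-CO2CH3; 9α-CH2ArA) | C13(OCCO3)CCC[C@H]2[C@](C(=O)OC)(Cc4cc(CO[Si](c5ccccc5)(c5ccccc5)C(C)(C)C)cc(OCc5ccccc5)c4OCOC)[C@@H](C)CC[C@]12C
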